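## Retrosynthetic overview
1. Target ⇒ hydrogenolysis of two benzyl ethers ⇒ O-sulfation of the only free OH (3-OH) of 5,7-di-O-benzylkaempferide.
2. 5,7-Di-O-benzylkaempferide ⇒ cyclodehydration (O1–C2) of an o-hydroxyaryl 2-hydroxy-1,3-diketone.
3. Key C2–C3 bond: the acyl anion of 4-methoxybenzaldehyde (carbene-derived enaminol) attacks the aldehyde carbon of an aryl glyoxal, joining two carbonyl carbons.
4. Aryl glyoxal ⇒ Riley oxidation of di-O-benzylphloracetophenone ⇒ phloracetophenone.
5. Ring order: rings A and B are bought. Ring C, the only ring formed, closes in the same flask as the key C–C bond.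

Assumption: the target has no stereocentre and is achiral, so no enantiomer question arises. Sulfate monoesters are drawn as free acids like the target SMILES, are handled as triethylammonium salts, and are freed on H+ resin in the last work-up.

## Route

Step 1
Reactants: 1 2',4',6'-trihydroxyacetophenone
Product: 2 1-[2,4-bis(benzyloxy)-6-hydroxyphenyl]ethan-1-one
Conditions: BnBr (2.1 equiv), K2CO3 (2.2 equiv), DMF, 60 °C
Reagents that add atoms: benzyl bromide, BrCc1ccccc1
Why: Williamson ether synthesis: the 4-OH and one of the two equivalent ortho OH groups are alkylated, after which the last OH is hydrogen-bonded to the acetyl C=O and does not react with the limited BnBr.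

Step 2
Reactants: 2 1-[2,4-bis(benzyloxy)-6-hydroxyphenyl]ethan-1-one
Product: 3 2-[2,4-bis(benzyloxy)-6-hydroxyphenyl]-2-oxoacetaldehyde (obtained as hydrate/cyclic hemiacetal, dried to the keto aldehyde)
Conditions: SeO2 (1.3 equiv), 1,4-dioxane/H2O 30:1, 95 °C; Celite filtration; PhMe azeotrope
Reagents that add atoms: selenium dioxide, O=[Se]=O
Why: Riley oxidation: SeO2 attacks the enol of the only enolisable position (the acetyl CH3) and loss of Se(0) gives the α-keto aldehyde, while benzyl ethers and the chelated phenol tolerate aqueous dioxane.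

Step 3
Reactants: 3 2-[2,4-bis(benzyloxy)-6-hydroxyphenyl]-2-oxoacetaldehyde; 4 4-methoxybenzaldehyde
Product: 8 5,7-bis(benzyloxy)-3-hydroxy-2-(4-methoxyphenyl)-4H-chromen-4-one, via Breslow enaminol 5 (not isolated), via hydroxy-diketone 6 (not isolated), via cyclic hemiketal 7 (not isolated)
Conditions: 4 (3 equiv), 2-(pentafluorophenyl)-6,7-dihydro-5H-pyrrolo[2,1-c][1,2,4]triazol-2-ium BF4 (15 mol %), i-Pr2NEt (30 mol %), 4 Å MS, THF, 40 °C, Ar, 3 added by syringe pump over 4 h; then TsOH·H2O (50 mol %), 60 °C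
Reagents that add atoms: none
Why: Proposed new method: the carbene adds to 4 and proton transfer gives enaminol 5, whose former carbonyl carbon is now nucleophilic; 5 attacks the non-enolisable and far more electrophilic aldehyde carbon of 3 (kept dilute to suppress its self-coupling) and releases the carbene to give racemic ketol 6; the phenol of 6 adds to the anisoyl C=O (7) and acid-catalysed loss of water gives the aromatic pyranone, erasing the transient stereocentres; if the carbene activates 3 instead, the isomeric ketol shares the same enediol and should funnel to the same flavonol; the closest known reaction types are NHC-catalysed crossed benzoin reactions of aryl aldehydes with activated carbonyl acceptors (α-keto esters, trifluoromethyl ketones) and the acid cyclodehydration of o-hydroxyaryl 1,3-diketones used after Baker–Venkataraman rearrangements.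

Step 4
Reactants: 8 5,7-bis(benzyloxy)-3-hydroxy-2-(4-methoxyphenyl)-4H-chromen-4-one
Product: 9 5,7-bis(benzyloxy)-2-(4-methoxyphenyl)-4-oxo-4H-chromen-3-yl hydrogen sulfate (handled as the Et3NH+ salt)
Conditions: SO3·NEt3 (3 equiv), Et3N (2 equiv), DMF, 45 °C; MeOH quench; SiO2, CH2Cl2/MeOH/1% Et3N
Reagents that add atoms: sulfur trioxide–triethylamine complex, CC[N+](CC)(CC)S(=O)(=O)[O-]
Why: O-sulfation by SO3 transfer from an amine–SO3 complex: the 3-OH is the only free hydroxyl in 8, so only the 3-O-sulfate can form, and the lipophilic ammonium salt can be chromatographed.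

Step 5
Reactants: 9 5,7-bis(benzyloxy)-2-(4-methoxyphenyl)-4-oxo-4H-chromen-3-yl hydrogen sulfate
Product: 10 kaempferide 3-O-sulfate [5,7-dihydroxy-2-(4-methoxyphenyl)-4-oxo-4H-chromen-3-yl hydrogen sulfate]
Conditions: H2 (1 atm), 10% Pd/C, MeOH/THF 1:1, rt; filter; Dowex 50W-X8 (H+), H2O/MeOH, 0 °C; lyophilise
Reagents that add atoms: none
Why: Catalytic hydrogenolysis of aryl benzyl ethers: the S(VI) sulfate monoester anion neither poisons Pd nor cleaves at neutral pH, the chromone C2=C3 bond is not reduced at 1 atm, and a brief cold H+ exchange gives the free hydrogen sulfate.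

## Compound list
1 | 2',4',6'-trihydroxyacetophenone (phloracetophenone) | CC(=O)c1c(O)cc(O)cc1O | starting material
2 | 1-[2,4-bis(benzyloxy)-6-hydroxyphenyl]ethan-1-one | CC(=O)c1c(O)cc(OCc2ccccc2)cc1OCc1ccccc1 | intermediate
3 | 2-[2,4-bis(benzyloxy)-6-hydroxyphenyl]-2-oxoacetaldehyde | O=CC(=O)c1c(O)cc(OCc2ccccc2)cc1OCc1ccccc1 | intermediate
4 | 4-methoxybenzaldehyde | COc1ccc(C=O)cc1 | starting material
5 | Breslow enaminol from 4 and the triazolylidene (C=C geometry undefined; not isolated) | COc1ccc(cc1)C(O)=C1N(N=C2CCCN12)c1c(F)c(F)c(F)c(F)c1F | intermediate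
6 | 1-[2,4-bis(benzyloxy)-6-hydroxyphenyl]-2-hydroxy-3-(4-methoxyphenyl)propane-1,3-dione (racemic; not isolated) | COc1ccc(cc1)C(=O)C(O)C(=O)c1c(O)cc(OCc2ccccc2)cc1OCc1ccccc1 | intermediate
7 | 5,7-bis(benzyloxy)-2,3-dihydroxy-2-(4-methoxyphenyl)chroman-4-one (racemic diastereomer mixture; not isolated) | COc1ccc(cc1)C1(O)Oc2cc(OCc3ccccc3)cc(OCc3ccccc3)c2C(=O)C1O | intermediate
8 | 5,7-bis(benzyloxy)-3-hydroxy-2-(4-methoxyphenyl)-4H-chromen-4-one | COc1ccc(cc1)-c1oc2cc(OCc3ccccc3)cc(OCc3ccccc3)c2c(=O)c1O | intermediate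
9 | 5,7-bis(benzyloxy)-2-(4-methoxyphenyl)-4-oxo-4H-chromen-3-yl hydrogen sulfate | COc1ccc(cc1)-c1oc2cc(OCc3ccccc3)cc(OCc3ccccc3)c2c(=O)c1OS(=O)(=O)O | intermediate
10 | kaempferide 3-O-sulfate (achiral) | COc1ccc(-c2oc3cc(O)cc(O)c3c(=O)c2OS(=O)(=O)O)cc1 | target

## Step count
Total steps: 5.
Longest linear sequence: 5 (1 → 2 → 3 → 8 → 9 → 10); 4 enters at step 3.

## Steps most likely to fail

**Step 3.** The carbene may prefer the glyoxal. That could lead to redox isomerisation to an α-hydroxy acyl azolium, which the ortho phenol would trap, or to glyoxal self-coupling or anisoin build-up.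

The fallback sets out from 4, meets 3, and comes back at 6 and hence 8. It replaces the catalytic acyl anion by a stoichiometric, polarity-fixed one.
- 4 with propane-1,3-dithiol and BF3·OEt2 gives 2-(4-methoxyphenyl)-1,3-dithiane F1.
- n-BuLi (THF, −78 °C) converts this into 2-lithio-2-(4-methoxyphenyl)-1,3-dithiane F2.
- 2.2 equiv of this anion are added to anhydrous 3; the first equivalent only removes the phenol proton. Attack at the aldehyde carbon gives 1-[2,4-bis(benzyloxy)-6-hydroxyphenyl]-2-hydroxy-2-[2-(4-methoxyphenyl)-1,3-dithian-2-yl]ethan-1-one F3.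
- Hg(ClO4)2/CaCO3 in aqueous THF unmasks the ketone to 6, which TsOH closes to 8 as in step 3.

**Step 2.** SeO2 may selenate the very electron-rich ring or over-oxidise the o-hydroxyaryl glyoxal.

The fallback sets out from 2 and comes back at 3. It installs the oxygen by enol-ether epoxidation and then oxidises an alcohol.
- TMSOTf/Et3N (CH2Cl2, 0 °C) gives {1-[2,4-bis(benzyloxy)-6-(trimethylsilyloxy)phenyl]ethenyl}oxy(trimethyl)silane F4.
- Rubottom oxidation (mCPBA, NaHCO3, CH2Cl2, −20 °C; then citric acid/MeOH) gives 1-[2,4-bis(benzyloxy)-6-hydroxyphenyl]-2-hydroxyethan-1-one F5.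
- Cu(OAc)2 in MeOH under air oxidises the primary ketol to 3.

**Step 5.** Debenzylation may be slow on the salt, or the sulfate may be lost during hydrogenolysis or acid release.

The fallback sets out from 8 and comes back at 10, leaving out 9. Regiocontrol moves from protecting groups to an enzyme.
- H2, Pd/C on 8 gives kaempferide F6.
- Excess SO3·NEt3 (DMF, 45 °C) gives kaempferide 3,7-di-O-sulfate F7; the chelated 5-OH stays free.
- Arylsulfatase (Helix pomatia, acetate buffer, 37 °C) hydrolyses the true aryl sulfate at O-7. The 3-sulfate is not a substrate, so this gives 10 after cold H+ exchange.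

## Further compounds
F1 | step 3 | 2-(4-methoxyphenyl)-1,3-dithiane | COc1ccc(cc1)C1SCCCS1
F2 | step 3 | 2-lithio-2-(4-methoxyphenyl)-1,3-dithiane | [Li]C1(SCCCS1)c1ccc(OC)cc1
F3 | step 3 | 1-[2,4-bis(benzyloxy)-6-hydroxyphenyl]-2-hydroxy-2-[2-(4-methoxyphenyl)-1,3-dithian-2-yl]ethan-1-one (racemic) | COc1ccc(cc1)C1(SCCCS1)C(O)C(=O)c1c(O)cc(OCc2ccccc2)cc1OCc1ccccc1
F4 | step 2 | {1-[2,4-bis(benzyloxy)-6-(trimethylsilyloxy)phenyl]ethenyl}oxy(trimethyl)silane | C=C(O[Si](C)(C)C)c1c(O[Si](C)(C)C)cc(OCc2ccccc2)cc1OCc1ccccc1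
F5 | step 2 | 1-[2,4-bis(benzyloxy)-6-hydroxyphenyl]-2-hydroxyethan-1-one | OCC(=O)c1c(O)cc(OCc2ccccc2)cc1OCc1ccccc1
F6 | step 5 | kaempferide | COc1ccc(cc1)-c1oc2cc(O)cc(O)c2c(=O)c1O
F7 | step 5 | kaempferide 3,7-di-O-sulfate | COc1ccc(cc1)-c1oc2cc(OS(=O)(=O)O)cc(O)c2c(=O)c1OS(=O)(=O)O
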